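## Retrosynthetic overview

1. Target 31 ⇐ removal of the C10 silyl ether from macrocycle 30 ⇐ Nozaki–Hiyama–Kishi closure of C3–C4 in the open-chain (Z)-vinyl iodide / cis-epoxy aldehyde 29 (ten-membered carbocycle formed last).
2. 29 ⇐ C8 angeloylation, α-methylenation and oxidative lactonisation (γ-lactone formed second) of iodo diol 20; its C6 carbinol and Z-iodoalkene come from an ynone by transfer hydrogenation, trans-hydrosilylation and iododesilylation.
3. C7 and C8 ⇐ ketoreductase dynamic kinetic reduction of the α-allyl β-keto ester 10.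
4. 10 ⇐ C9–C10 bond by chelation-controlled addition of the dianion of 9 to the cis-epoxy methyl ketone 6 (sets C10).
5. 6 ⇐ Sharpless asymmetric epoxidation of mono-protected (Z)-but-2-ene-1,4-diol (epoxide ring formed first; sets C1 and C2).

Locants used below: C1/C2 epoxide carbons (C1 next to C10), C3 secondary carbinol, C4 (methyl C15)=C5, C6 lactone O–CH, C7 ring-fusion CH, C8 angelate-bearing CH, C9 CH2, C10 tertiary carbinol (methyl C14), C11 lactone α-carbon, C12 lactone carbonyl, C13 exocyclic CH2. The target is 1R,2R,3R,6S,7R,8R,10R, 4Z, with a Z (angelate) ester. PMB = 4-methoxybenzyl, TES = triethylsilyl.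

Assumption: all named reagents (including 1-propynyllithium, angelic acid and a ketoreductase screening panel from which an anti-selective enzyme is chosen) are taken as commercial.

## Route

Step 1
Reactants: 1 (Z)-but-2-ene-1,4-diol
Product: 2 (Z)-4-(PMB-oxy)but-2-en-1-ol
Conditions: 1 (3 equiv), NaH (1 equiv), PMBCl (1 equiv), n-Bu4NI (cat.), THF, 0 °C to rt
Reagents that add atoms: 4-methoxybenzyl chloride, COc1ccc(CCl)cc1
Why: Williamson monoalkylation of the mono-alkoxide of the symmetric diol (diol in excess) gives the mono-ether, and no stereocentre is formed.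

Step 2
Reactants: 2 (Z)-4-(PMB-oxy)but-2-en-1-ol
Product: 3 cis-epoxy alcohol [(2S,3R)-3-(PMB-oxymethyl)oxiran-2-yl]methanol
Conditions: Ti(OiPr)4 (10 mol %), L-(+)-diethyl tartrate (12 mol %), t-BuOOH, 4 Å MS, CH2Cl2, −20 °C
Reagents that add atoms: tert-butyl hydroperoxide, CC(C)(C)OO
Why: Sharpless asymmetric epoxidation, in which the Ti(OiPr)4/L-(+)-tartrate catalyst delivers the peroxide oxygen to one enantiotopic face of the Z-allylic alcohol and so sets C1 and C2 (about 90% ee, upgraded later when diastereomers are separated).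

Step 3
Reactants: 3 cis-epoxy alcohol
Product: 4 cis-epoxy aldehyde (2R,3R)-3-(PMB-oxymethyl)oxirane-2-carbaldehyde
Conditions: TEMPO (10 mol %), PhI(OAc)2, CH2Cl2, rt
Reagents that add atoms: none
Why: Oxoammonium (TEMPO) oxidation stops at the aldehyde under neutral conditions that neither open nor epimerise the cis-epoxide.

Step 4
Reactants: 4 cis-epoxy aldehyde
Product: 5 1-[(2S,3R)-3-(PMB-oxymethyl)oxiran-2-yl]ethan-1-ol (both carbinol epimers)
Conditions: MeMgBr, THF, −78 °C; aqueous work-up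
Reagents that add atoms: methylmagnesium bromide, C[Mg]Br
Why: Grignard addition brings in C14, and the new carbinol configuration is irrelevant because it is oxidised in the next step.

Step 5
Reactants: 5 epoxy carbinol
Product: 6 cis-epoxy methyl ketone 1-[(2R,3R)-3-(PMB-oxymethyl)oxiran-2-yl]ethan-1-one
Conditions: Dess–Martin periodinane, pyridine, CH2Cl2, 0 °C to rt
Reagents that add atoms: none
Why: Dess–Martin oxidation of the secondary alcohol gives the α,β-epoxy ketone without touching the epoxide or the PMB ether.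

Step 6
Reactants: 7 ethyl acetoacetate; 8 allyl bromide
Product: 9 ethyl 2-acetylpent-4-enoate (racemic, enolisable)
Conditions: K2CO3, acetone, reflux
Reagents that add atoms: none
Why: Acetoacetic ester C-alkylation of the β-keto ester enolate with a reactive allylic bromide; the α-centre is configurationally labile, which step 8 exploits.

Step 7
Reactants: 6 cis-epoxy methyl ketone; 9 ethyl 2-acetylpent-4-enoate
Product: 10 ethyl (5R)-2-allyl-5-hydroxy-5-[(2R,3R)-3-(PMB-oxymethyl)oxiran-2-yl]-3-oxohexanoate (C7 epimers)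
Conditions: 9 (2 equiv), NaH then n-BuLi, THF, 0 °C; CeCl3, −78 °C; then 6, −78 °C; AcOH quench
Reagents that add atoms: none
Why: Weiler γ-addition of the acetoacetate dianion as its CeCl3-derived cerium dienolate (which suppresses enolisation and retro-aldol) to the ketone held in a five-membered chelate with the epoxide oxygen, so that C9 enters anti to the epoxide C1–C2 bond (Cram-chelate control, the sense seen in Zn(BH4)2 reductions of epoxy ketones) and sets C10 as R.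

Step 8
Reactants: 10 α-allyl δ-hydroxy β-keto ester
Product: 11 ethyl (2R,3R,5R)-2-allyl-3,5-dihydroxy-5-[(2R,3R)-3-(PMB-oxymethyl)oxiran-2-yl]hexanoate
Conditions: ketoreductase (NADPH-dependent alcohol dehydrogenase, anti-selective panel hit), NADP+ (cat.), i-PrOH (10% v/v), KH2PO4/K2HPO4 buffer pH 7.0, 30 °C
Reagents that add atoms: none
Why: Ketoreductase dynamic reductive kinetic resolution, in which the C7 epimers interconvert through the enol at pH 7 while the enzyme reduces only one of them from one carbonyl face, setting C7 and C8 (anti) under catalyst control.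

Step 9
Reactants: 11 diol ester
Product: 12 bis-TES ether ethyl (2R,3R,5R)-2-allyl-5-[(2R,3R)-3-(PMB-oxymethyl)oxiran-2-yl]-3,5-bis(triethylsilyloxy)hexanoate
Conditions: Et3SiOTf (3 equiv), 2,6-lutidine, CH2Cl2, −78 to 0 °C
Reagents that add atoms: triethylsilyl trifluoromethanesulfonate, CC[Si](CC)(CC)OS(=O)(=O)C(F)(F)F
Why: Silyl triflate silylation is strong enough to cap both the secondary and the hindered tertiary hydroxyl, while 2,6-lutidine keeps the medium non-acidic for the epoxide.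

Step 10
Reactants: 12 bis-TES ether
Product: 14 aldehyde ethyl (2R,3R,5R)-2-(2-oxoethyl)-5-[(2R,3R)-3-(PMB-oxymethyl)oxiran-2-yl]-3,5-bis(triethylsilyloxy)hexanoate, via vicinal diol 13 (not isolated)
Conditions: OsO4 (2 mol %), NaIO4, 2,6-lutidine, dioxane/H2O, rt
Reagents that add atoms: osmium tetroxide, O=[Os](=O)(=O)=O; sodium periodate, [Na+].[O-]I(=O)(=O)=O
Why: Lemieux–Johnson cleavage (catalytic dihydroxylation then periodate scission) of the only alkene present removes the terminal carbon and leaves C12 as an aldehyde.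

Step 11
Reactants: 14 aldehyde
Product: 16 lactone (3R)-3-{(1R,3R)-3-[(2R,3R)-3-(PMB-oxymethyl)oxiran-2-yl]-1,3-bis(triethylsilyloxy)butyl}oxolan-2-one, via hydroxy ester 15 (not isolated)
Conditions: NaBH4, EtOH, −20 °C; then PPTS (cat.), CH2Cl2, rt
Reagents that add atoms: none
Why: Chemoselective borohydride reduction of the aldehyde beside the ester followed by five-ring lactonisation (transesterification), which parks C12 as a lactone oxygen and activates C6 as a lactone carbonyl.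

Step 12
Reactants: 16 lactone
Product: 17 hydroxy ynone (5R,6R,8R)-5-(2-hydroxyethyl)-8-[(2R,3R)-3-(PMB-oxymethyl)oxiran-2-yl]-6,8-bis(triethylsilyloxy)non-2-yn-4-one
Conditions: 1-propynyllithium (1.5 equiv), THF, −78 °C; aqueous work-up
Reagents that add atoms: 1-propynyllithium, [Li]C#CC
Why: Alkynyllithium addition to the lactone stops at the tetrahedral lithium hemiketal at −78 °C, which opens on work-up to the ynone and frees the C12 hydroxyl (C4, C5 and C15 introduced).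

Step 13
Reactants: 17 hydroxy ynone
Product: 18 propargylic diol (4R,5S,6R,8R)-5-(2-hydroxyethyl)-8-[(2R,3R)-3-(PMB-oxymethyl)oxiran-2-yl]-6,8-bis(triethylsilyloxy)non-2-yn-4-ol
Conditions: Ru[(R,R)-TsNCHPhCHPhNH](η6-p-cymene) (2 mol %), i-PrOH, rt
Reagents that add atoms: none
Why: Noyori asymmetric transfer hydrogenation of the ynone, in which the Ru[(R,R)-TsNCHPhCHPhNH](η6-p-cymene) catalyst distinguishes alkynyl from alkyl and gives the (R)-propargylic alcohol at C6 under catalyst control.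

Step 14
Reactants: 18 propargylic diol
Product: 19 (Z)-vinylsilane (2Z,4R,5S,6R,8R)-5-(2-hydroxyethyl)-8-[(2R,3R)-3-(PMB-oxymethyl)oxiran-2-yl]-2-(triethylsilyl)-6,8-bis(triethylsilyloxy)non-2-en-4-ol
Conditions: Et3SiH (1.5 equiv), [Cp*Ru(MeCN)3]PF6 (3 mol %), CH2Cl2, 0 °C to rt
Reagents that add atoms: triethylsilane, CC[SiH](CC)CC
Why: Trost trans-hydrosilylation adds H and Si anti across the alkyne with silicon distal to the propargylic hydroxyl, so silicon sits on C4 cis to C6.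

Step 15
Reactants: 19 (Z)-vinylsilane
Product: 20 (Z)-vinyl iodide diol (2Z,4R,5S,6R,8R)-5-(2-hydroxyethyl)-2-iodo-8-[(2R,3R)-3-(PMB-oxymethyl)oxiran-2-yl]-6,8-bis(triethylsilyloxy)non-2-en-4-ol
Conditions: N-iodosuccinimide (1.1 equiv), 2,6-lutidine, (CF3)2CHOH/CH2Cl2, 0 °C, 10 min
Reagents that add atoms: N-iodosuccinimide, O=C1CCC(=O)N1I
Why: Electrophilic ipso-iododesilylation (β-silyl cation, then loss of silicon) proceeds with retention of alkene geometry and gives the Z-iodoalkene needed for the ring closure.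

Step 16
Reactants: 20 (Z)-vinyl iodide diol
Product: 22 cis-lactone (4S,5R)-5-[(1Z)-2-iodoprop-1-en-1-yl]-4-{(1R,3R)-3-[(2R,3R)-3-(PMB-oxymethyl)oxiran-2-yl]-1,3-bis(triethylsilyloxy)butyl}oxolan-2-one, via lactol 21 (not isolated)
Conditions: TEMPO (20 mol %), PhI(OAc)2 (2.5 equiv), CH2Cl2, rt
Reagents that add atoms: none
Why: Oxidative lactonisation of a 1,4-diol, in which TEMPO oxidises the primary alcohol first, the aldehyde closes onto the C6 hydroxyl and the lactol is oxidised on to the cis-fused γ-lactone without touching C6 or C7.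

Step 17
Reactants: 22 cis-lactone
Product: 23 Mannich base, the 3-[(dimethylamino)methyl] derivative of 22 (C11 epimers)
Conditions: LiN(iPr)2 (1.3 equiv), THF, −78 °C; then Me2N=CH2 I, −78 to 0 °C
Reagents that add atoms: N,N-dimethylmethyleneiminium iodide (Eschenmoser's salt), C=[N+](C)C.[I-]
Why: Mannich reaction of the lactone lithium enolate with Eschenmoser's salt introduces C13 at C11, whose configuration is irrelevant.

Step 18
Reactants: 23 Mannich base
Product: 24 trimethylammonium iodide of 23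
Conditions: MeI (excess), MeOH, rt
Reagents that add atoms: iodomethane, CI
Why: Menshutkin N-methylation turns the amine into a trimethylammonium leaving group.

Step 19
Reactants: 24 trimethylammonium iodide
Product: 25 α-methylene lactone (4S,5R)-5-[(1Z)-2-iodoprop-1-en-1-yl]-3-methylidene-4-{(1R,3R)-3-[(2R,3R)-3-(PMB-oxymethyl)oxiran-2-yl]-1,3-bis(triethylsilyloxy)butyl}oxolan-2-one
Conditions: aq. NaHCO3, CH2Cl2, rt
Reagents that add atoms: none
Why: Mild-base E1cB (Hofmann-type) elimination of trimethylamine gives the exocyclic methylene.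

Step 20
Reactants: 25 α-methylene lactone
Product: 26 C8 alcohol (4R,5R)-4-{(1R,3R)-1-hydroxy-3-[(2R,3R)-3-(PMB-oxymethyl)oxiran-2-yl]-3-(triethylsilyloxy)butyl}-5-[(1Z)-2-iodoprop-1-en-1-yl]-3-methylideneoxolan-2-one
Conditions: HF·pyridine, pyridine, THF, 0 °C, monitored
Reagents that add atoms: none
Why: Buffered fluoride desilylation cleaves the secondary TES ether much faster than the hindered tertiary one (steric differentiation).

Step 21
Reactants: 26 C8 alcohol
Product: 27 C8 angelate of 26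
Conditions: angelic acid, 2,4,6-Cl3C6H2COCl, Et3N, toluene, rt; then 26, DMAP, toluene, rt to 40 °C
Reagents that add atoms: angelic acid [(2Z)-2-methylbut-2-enoic acid], C/C=C(/C)C(O)=O
Why: Yamaguchi esterification through the mixed trichlorobenzoic anhydride acylates the secondary alcohol without Z-to-E isomerisation of the angelate, and it is run promptly so that the free C8 hydroxyl does not translactonise.

Step 22
Reactants: 27 angelate
Product: 28 primary alcohol, 27 with the C3 PMB ether replaced by OH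
Conditions: DDQ (1.5 equiv), CH2Cl2/pH 7 buffer, 0 °C to rt
Reagents that add atoms: none
Why: Oxidative PMB cleavage (hydride abstraction by DDQ, hydrolysis of the oxocarbenium ion) frees the C3 alcohol beside silyl ether, esters, epoxide and vinyl iodide.

Step 23
Reactants: 28 primary alcohol
Product: 29 cis-epoxy aldehyde, 28 with C3 as CHO
Conditions: Dess–Martin periodinane, pyridine, CH2Cl2, 0 °C
Reagents that add atoms: none
Why: Dess–Martin oxidation gives the epoxy aldehyde under buffered, non-epimerising conditions, and the silylated quaternary C10 oxygen cannot form a lactol with it.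

Step 24
Reactants: 29 cis-epoxy aldehyde
Product: 30 macrocycle, the 10-O-TES ether of the target
Conditions: CrCl2 (15 equiv), NiCl2 (0.15 equiv), degassed DMSO, 0.002 M, rt
Reagents that add atoms: none
Why: Nozaki–Hiyama–Kishi macrocyclisation, in which NiCl2-derived zerovalent nickel inserts into the vinyl iodide with retention of the Z geometry, the alkenyl group passes to chromium and adds to the aldehyde anti to the epoxide C–O bond (Felkin–Anh), closing the ten-membered ring and setting C3 as the R (erythro) epoxy alcohol.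

Step 25
Reactants: 30 macrocycle
Product: 31 target
Conditions: HF·pyridine, pyridine, THF, 0 °C to rt
Reagents that add atoms: none
Why: Fluoride cleavage of the remaining tertiary silyl ether under buffered conditions leaves the epoxide, the α-methylene lactone and the angelate intact.

## Compound list

1 | (2Z)-but-2-ene-1,4-diol | OC/C=C\CO | starting material
2 | (2Z)-4-[(4-methoxyphenyl)methoxy]but-2-en-1-ol | COc1ccc(COC/C=C\CO)cc1 | intermediate
3 | [(2S,3R)-3-{[(4-methoxyphenyl)methoxy]methyl}oxiran-2-yl]methanol | COc1ccc(COC[C@H]2O[C@H]2CO)cc1 | intermediate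
4 | (2R,3R)-3-{[(4-methoxyphenyl)methoxy]methyl}oxirane-2-carbaldehyde | COc1ccc(COC[C@H]2O[C@H]2C=O)cc1 | intermediate
5 | 1-[(2S,3R)-3-{[(4-methoxyphenyl)methoxy]methyl}oxiran-2-yl]ethan-1-ol (carbinol epimers) | COc1ccc(COC[C@H]2O[C@H]2C(C)O)cc1 | intermediate
6 | 1-[(2R,3R)-3-{[(4-methoxyphenyl)methoxy]methyl}oxiran-2-yl]ethan-1-one | COc1ccc(COC[C@H]2O[C@H]2C(C)=O)cc1 | intermediate
7 | ethyl 3-oxobutanoate (ethyl acetoacetate) | CCOC(=O)CC(C)=O | starting material
8 | 3-bromoprop-1-ene (allyl bromide) | C=CCBr | starting material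
9 | ethyl 2-acetylpent-4-enoate (racemic) | CCOC(=O)C(CC=C)C(C)=O | intermediate
10 | ethyl (5R)-5-hydroxy-5-[(2R,3R)-3-{[(4-methoxyphenyl)methoxy]methyl}oxiran-2-yl]-3-oxo-2-(prop-2-en-1-yl)hexanoate (C2 epimers) | COc1ccc(COC[C@H]2O[C@H]2[C@](C)(O)CC(=O)C(CC=C)C(=O)OCC)cc1 | intermediate
11 | ethyl (2R,3R,5R)-3,5-dihydroxy-5-[(2R,3R)-3-{[(4-methoxyphenyl)methoxy]methyl}oxiran-2-yl]-2-(prop-2-en-1-yl)hexanoate | COc1ccc(COC[C@H]2O[C@H]2[C@](C)(O)C[C@@H](O)[C@@H](CC=C)C(=O)OCC)cc1 | intermediate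
12 | ethyl (2R,3R,5R)-5-[(2R,3R)-3-{[(4-methoxyphenyl)methoxy]methyl}oxiran-2-yl]-2-(prop-2-en-1-yl)-3,5-bis[(triethylsilyl)oxy]hexanoate | COc1ccc(COC[C@H]2O[C@H]2[C@](C)(O[Si](CC)(CC)CC)C[C@@H](O[Si](CC)(CC)CC)[C@@H](CC=C)C(=O)OCC)cc1 | intermediate
13 | ethyl (2R,3R,5R)-2-(2,3-dihydroxypropyl)-5-[(2R,3R)-3-{[(4-methoxyphenyl)methoxy]methyl}oxiran-2-yl]-3,5-bis[(triethylsilyl)oxy]hexanoate (diol epimers) | COc1ccc(COC[C@H]2O[C@H]2[C@](C)(O[Si](CC)(CC)CC)C[C@@H](O[Si](CC)(CC)CC)[C@@H](CC(O)CO)C(=O)OCC)cc1 | intermediate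
14 | ethyl (2R,3R,5R)-5-[(2R,3R)-3-{[(4-methoxyphenyl)methoxy]methyl}oxiran-2-yl]-2-(2-oxoethyl)-3,5-bis[(triethylsilyl)oxy]hexanoate | COc1ccc(COC[C@H]2O[C@H]2[C@](C)(O[Si](CC)(CC)CC)C[C@@H](O[Si](CC)(CC)CC)[C@@H](CC=O)C(=O)OCC)cc1 | intermediate
15 | ethyl (2R,3R,5R)-2-(2-hydroxyethyl)-5-[(2R,3R)-3-{[(4-methoxyphenyl)methoxy]methyl}oxiran-2-yl]-3,5-bis[(triethylsilyl)oxy]hexanoate | COc1ccc(COC[C@H]2O[C@H]2[C@](C)(O[Si](CC)(CC)CC)C[C@@H](O[Si](CC)(CC)CC)[C@@H](CCO)C(=O)OCC)cc1 | intermediate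
16 | (3R)-3-{(1R,3R)-3-[(2R,3R)-3-{[(4-methoxyphenyl)methoxy]methyl}oxiran-2-yl]-1,3-bis[(triethylsilyl)oxy]butyl}oxolan-2-one | COc1ccc(COC[C@H]2O[C@H]2[C@](C)(O[Si](CC)(CC)CC)C[C@@H](O[Si](CC)(CC)CC)[C@H]3CCOC3=O)cc1 | intermediate
17 | (5R,6R,8R)-5-(2-hydroxyethyl)-8-[(2R,3R)-3-{[(4-methoxyphenyl)methoxy]methyl}oxiran-2-yl]-6,8-bis[(triethylsilyl)oxy]non-2-yn-4-one | COc1ccc(COC[C@H]2O[C@H]2[C@](C)(O[Si](CC)(CC)CC)C[C@@H](O[Si](CC)(CC)CC)[C@@H](CCO)C(=O)C#CC)cc1 | intermediate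
18 | (4R,5S,6R,8R)-5-(2-hydroxyethyl)-8-[(2R,3R)-3-{[(4-methoxyphenyl)methoxy]methyl}oxiran-2-yl]-6,8-bis[(triethylsilyl)oxy]non-2-yn-4-ol | COc1ccc(COC[C@H]2O[C@H]2[C@](C)(O[Si](CC)(CC)CC)C[C@@H](O[Si](CC)(CC)CC)[C@@H](CCO)[C@@H](O)C#CC)cc1 | intermediate
19 | (2Z,4R,5S,6R,8R)-5-(2-hydroxyethyl)-8-[(2R,3R)-3-{[(4-methoxyphenyl)methoxy]methyl}oxiran-2-yl]-2-(triethylsilyl)-6,8-bis[(triethylsilyl)oxy]non-2-en-4-ol | COc1ccc(COC[C@H]2O[C@H]2[C@](C)(O[Si](CC)(CC)CC)C[C@@H](O[Si](CC)(CC)CC)[C@@H](CCO)[C@@H](O)/C=C(/C)[Si](CC)(CC)CC)cc1 | intermediate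
20 | (2Z,4R,5S,6R,8R)-5-(2-hydroxyethyl)-2-iodo-8-[(2R,3R)-3-{[(4-methoxyphenyl)methoxy]methyl}oxiran-2-yl]-6,8-bis[(triethylsilyl)oxy]non-2-en-4-ol | COc1ccc(COC[C@H]2O[C@H]2[C@](C)(O[Si](CC)(CC)CC)C[C@@H](O[Si](CC)(CC)CC)[C@@H](CCO)[C@@H](O)/C=C(/C)I)cc1 | intermediate
21 | (4S,5R)-5-[(1Z)-2-iodoprop-1-en-1-yl]-4-{(1R,3R)-3-[(2R,3R)-3-{[(4-methoxyphenyl)methoxy]methyl}oxiran-2-yl]-1,3-bis[(triethylsilyl)oxy]butyl}oxolan-2-ol (anomers) | COc1ccc(COC[C@H]2O[C@H]2[C@](C)(O[Si](CC)(CC)CC)C[C@@H](O[Si](CC)(CC)CC)[C@H]3CC(O)O[C@H]3/C=C(/C)I)cc1 | intermediate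
22 | (4S,5R)-5-[(1Z)-2-iodoprop-1-en-1-yl]-4-{(1R,3R)-3-[(2R,3R)-3-{[(4-methoxyphenyl)methoxy]methyl}oxiran-2-yl]-1,3-bis[(triethylsilyl)oxy]butyl}oxolan-2-one | COc1ccc(COC[C@H]2O[C@H]2[C@](C)(O[Si](CC)(CC)CC)C[C@@H](O[Si](CC)(CC)CC)[C@H]3CC(=O)O[C@H]3/C=C(/C)I)cc1 | intermediate
23 | 3-[(dimethylamino)methyl] derivative of 22 (C3 epimers of the oxolanone) | COc1ccc(COC[C@H]2O[C@H]2[C@](C)(O[Si](CC)(CC)CC)C[C@@H](O[Si](CC)(CC)CC)[C@H]3C(CN(C)C)C(=O)O[C@H]3/C=C(/C)I)cc1 | intermediate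
24 | N,N,N-trimethylammonium iodide of 23 | COc1ccc(COC[C@H]2O[C@H]2[C@](C)(O[Si](CC)(CC)CC)C[C@@H](O[Si](CC)(CC)CC)[C@H]3C(C[N+](C)(C)C)C(=O)O[C@H]3/C=C(/C)I)cc1.[I-] | intermediate
25 | (4S,5R)-5-[(1Z)-2-iodoprop-1-en-1-yl]-4-{(1R,3R)-3-[(2R,3R)-3-{[(4-methoxyphenyl)methoxy]methyl}oxiran-2-yl]-1,3-bis[(triethylsilyl)oxy]butyl}-3-methylideneoxolan-2-one | COc1ccc(COC[C@H]2O[C@H]2[C@](C)(O[Si](CC)(CC)CC)C[C@@H](O[Si](CC)(CC)CC)[C@H]3C(=C)C(=O)O[C@H]3/C=C(/C)I)cc1 | intermediate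
26 | (4R,5R)-4-{(1R,3R)-1-hydroxy-3-[(2R,3R)-3-{[(4-methoxyphenyl)methoxy]methyl}oxiran-2-yl]-3-[(triethylsilyl)oxy]butyl}-5-[(1Z)-2-iodoprop-1-en-1-yl]-3-methylideneoxolan-2-one | COc1ccc(COC[C@H]2O[C@H]2[C@](C)(O[Si](CC)(CC)CC)C[C@@H](O)[C@H]3C(=C)C(=O)O[C@H]3/C=C(/C)I)cc1 | intermediate
27 | (1R,3R)-1-{(2R,3R)-2-[(1Z)-2-iodoprop-1-en-1-yl]-4-methylidene-5-oxooxolan-3-yl}-3-[(2R,3R)-3-{[(4-methoxyphenyl)methoxy]methyl}oxiran-2-yl]-3-[(triethylsilyl)oxy]butyl (2Z)-2-methylbut-2-enoate | COc1ccc(COC[C@H]2O[C@H]2[C@](C)(O[Si](CC)(CC)CC)C[C@@H](OC(=O)/C(C)=C\C)[C@H]3C(=C)C(=O)O[C@H]3/C=C(/C)I)cc1 | intermediate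
28 | (1R,3R)-3-[(2R,3R)-3-(hydroxymethyl)oxiran-2-yl]-1-{(2R,3R)-2-[(1Z)-2-iodoprop-1-en-1-yl]-4-methylidene-5-oxooxolan-3-yl}-3-[(triethylsilyl)oxy]butyl (2Z)-2-methylbut-2-enoate | OC[C@H]1O[C@H]1[C@](C)(O[Si](CC)(CC)CC)C[C@@H](OC(=O)/C(C)=C\C)[C@H]2C(=C)C(=O)O[C@H]2/C=C(/C)I | intermediate
29 | (1R,3R)-3-[(2R,3S)-3-formyloxiran-2-yl]-1-{(2R,3R)-2-[(1Z)-2-iodoprop-1-en-1-yl]-4-methylidene-5-oxooxolan-3-yl}-3-[(triethylsilyl)oxy]butyl (2Z)-2-methylbut-2-enoate | O=C[C@H]1O[C@H]1[C@](C)(O[Si](CC)(CC)CC)C[C@@H](OC(=O)/C(C)=C\C)[C@H]2C(=C)C(=O)O[C@H]2/C=C(/C)I | intermediate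
30 | 10-O-triethylsilyl ether of the target (1R,2R,3R,6S,7R,8R,10R, 4Z in the route locants) | C=C1C(=O)O[C@H]2/C=C(/C)[C@@H](O)[C@H]3O[C@H]3[C@](C)(O[Si](CC)(CC)CC)C[C@@H](OC(=O)/C(C)=C\C)[C@@H]12 | intermediate
31 | (1R,2R,3R,4Z,6S,7R,8R,10R)-1,2-epoxy-3,10-dihydroxy-8-[(2Z)-2-methylbut-2-enoyloxy]germacra-4,11(13)-dien-12,6-olide (route locants) | C=C1C(=O)O[C@H]2/C=C(/C)[C@@H](O)[C@H]3O[C@H]3[C@](C)(O)C[C@@H](OC(=O)/C(C)=C\C)[C@@H]12 | target

## Step count and risks

Total steps: 25. Longest linear sequence: 24 steps (steps 1–5 and 7–25, from 1); step 6 is a one-step side branch.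

**Step 7** (C9–C10 bond and the C10 configuration). A non-chelated Felkin–Anh addition would give the C10 epimer, and the basic dianion can enolise 6. The fallback sets out from 9 and rejoins the route at 10. Compound 9 is silylated (Me3SiCl, Et3N) to ethyl 2-allyl-3-[(trimethylsilyl)oxy]but-2-enoate F1 and then (LiN(iPr)2, Me3SiCl, −78 °C) to the Chan-type diene 2-allyl-1-ethoxy-1,3-bis[(trimethylsilyl)oxy]buta-1,3-diene F2. F2 is added at −78 °C in CH2Cl2 to 6 pre-complexed with TiCl2(OiPr)2, so that a non-basic vinylogous Mukaiyama aldol attacks the rigid ketone–epoxide chelate from the same face, and citric acid work-up removes the silyl groups to give 10.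

**Step 8** (the enzyme must accept an α-allyl, δ-tertiary-hydroxy keto ester and give the anti isomer). The fallback sets out from 6 and rejoins at 11, setting C8 and then C7 by substrate control instead of by the enzyme. Ketone 6 is treated as in step 7 with the dianion of ethyl acetoacetate 7 to give ethyl (5R)-5-hydroxy-5-[(2R,3R)-3-{[(4-methoxyphenyl)methoxy]methyl}oxiran-2-yl]-3-oxohexanoate F3. Evans–Saksena reduction (Me4NBH(OAc)3, MeCN/AcOH, −30 °C; internal hydride delivery from the C10 alkoxyborohydride) then gives the anti diol ethyl (3R,5R)-3,5-dihydroxy-5-[(2R,3R)-3-{[(4-methoxyphenyl)methoxy]methyl}oxiran-2-yl]hexanoate F4. Fráter–Seebach allylation of its polyanion (LiN(iPr)2, THF/DMPU, −78 to −40 °C, then 8) alkylates C7 anti to the C8 alkoxide and gives 11.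

**Step 24** (strained ten-membered ring, with C3 set in the ring-closing event). The fallback sets out from 29 and rejoins at 30, with C3 set by a ketone reduction instead of by the C–C bond formation. The cyclisation is run as in step 24 and the product is taken on whatever its C3 ratio, the unwanted component being the (3S)-epimer of 30 F5. Dess–Martin oxidation of the mixture gives the macrocyclic epoxy enone, the 3-oxo analogue of 30 F6. Zn(BH4)2 (Et2O, −40 °C) reduces F6 through the ketone–epoxide chelate with hydride entering anti to the epoxide C–C bond and gives the (3R) alcohol 30.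

## Further compounds

F1 | step 7 | ethyl 2-allyl-3-[(trimethylsilyl)oxy]but-2-enoate (E/Z mixture) | CCOC(=O)C(CC=C)=C(C)O[Si](C)(C)C
F2 | step 7 | 2-allyl-1-ethoxy-1,3-bis[(trimethylsilyl)oxy]buta-1,3-diene (E/Z mixture) | CCOC(O[Si](C)(C)C)=C(CC=C)C(=C)O[Si](C)(C)C
F3 | step 8 | ethyl (5R)-5-hydroxy-5-[(2R,3R)-3-{[(4-methoxyphenyl)methoxy]methyl}oxiran-2-yl]-3-oxohexanoate | COc1ccc(COC[C@H]2O[C@H]2[C@](C)(O)CC(=O)CC(=O)OCC)cc1
F4 | step 8 | ethyl (3R,5R)-3,5-dihydroxy-5-[(2R,3R)-3-{[(4-methoxyphenyl)methoxy]methyl}oxiran-2-yl]hexanoate | COc1ccc(COC[C@H]2O[C@H]2[C@](C)(O)C[C@@H](O)CC(=O)OCC)cc1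
F5 | step 24 | (3S)-epimer of 30 | C=C1C(=O)O[C@H]2/C=C(/C)[C@H](O)[C@H]3O[C@H]3[C@](C)(O[Si](CC)(CC)CC)C[C@@H](OC(=O)/C(C)=C\C)[C@@H]12
F6 | step 24 | 3-oxo analogue of 30 (macrocyclic epoxy enone) | C=C1C(=O)O[C@H]2/C=C(/C)C(=O)[C@H]3O[C@H]3[C@](C)(O[Si](CC)(CC)CC)C[C@@H](OC(=O)/C(C)=C\C)[C@@H]12
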